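**Retrosynthetic overview**
- C2–OH: enantioselective aerobic hydroxylation of the 2-alkylbenzofuran-3(2H)-one in the last step.
- C2–C1' (side chain to heterocycle): Pd-catalysed allylation of a benzofuranone β-keto ester with the (8R)-hydroxyfarnesyl acetate, then loss of the ester.
- Key step, C8'–C9': titanocene-mediated radical coupling of an α-methyl enal with prenyl bromide (linear adduct); the 8R enantiomer is then selected by Sharpless kinetic resolution.
- Enal: hex-1-en-5-yne, Zr-catalysed carboalumination (2E alkene), then cross-metathesis with methacrolein (6E alkene).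
- Rings: benzene ring first (acetoacetate/crotonaldehyde annulation, aromatisation), furanone ring second (O-alkylation/Dieckmann).

Assumption 1: C2 is a hemiketal carbon that can epimerise by ring–chain tautomerism, so it is set last and the product is kept neutral, cold and aprotic.
Assumption 2: the sense of induction of the catalyst in step 10 is checked in the first run; of the two pseudo-enantiomeric salts, the one that gives 2R is used.

Step 1
Reactants: 1 hex-1-en-5-yne
Product: 4 (2E)-3-methylhepta-2,6-dien-1-yl acetate, via alkenylalane 2 (not isolated), via aluminium alkoxide 3 (not isolated)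
Conditions: Me3Al (2 equiv), Cp2ZrCl2 (0.2 equiv), CH2Cl2, 0 °C to rt; n-BuLi, THF, −78 °C, then (CH2O)n, rt; Ac2O, DMAP, 0 °C to rt
Reagents that add atoms: trimethylaluminium C[Al](C)C; paraformaldehyde (as formaldehyde) C=O; acetic anhydride CC(=O)OC(C)=O
Why: Negishi zirconium-catalysed carboalumination adds Me and Al syn across the terminal alkyne only, which fixes the 2E trisubstituted alkene; the alanate is hydroxymethylated with retention and the aluminium alkoxide is acetylated in the same flask.

Step 2
Reactants: 4 (2E)-3-methylhepta-2,6-dien-1-yl acetate; 5 methacrolein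
Product: 6 (2E,6E)-3,7-dimethyl-8-oxoocta-2,6-dien-1-yl acetate
Conditions: 5 (5 equiv), second-generation Hoveyda–Grubbs catalyst RuCl2(H2IMes)(=CH-C6H4-2-OiPr) (3 mol%), CH2Cl2, 40 °C
Reagents that add atoms: none
Why: Olefin cross-metathesis of the terminal alkene with the 1,1-disubstituted enal gives the thermodynamically favoured E α-methyl enal; the trisubstituted alkene and the allylic acetate do not take part.

Step 3
Reactants: 6 (2E,6E)-3,7-dimethyl-8-oxoocta-2,6-dien-1-yl acetate; 7 prenyl bromide
Product: 9 (2E,6E)-8-hydroxy-3,7,11-trimethyldodeca-2,6,10-trien-1-yl acetate (racemic at C8), via silyl ether 8 (not isolated)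
Conditions: Cp2TiCl2 (0.2 equiv), Mn dust (8 equiv), Me3SiCl (4 equiv), 2,4,6-collidine (7 equiv), THF, rt, slow addition of 6 and 7 (2.5 equiv); then 1 M HCl, THF, 0 °C
Reagents that add atoms: none
Why: Cp2TiCl (trivalent titanium, made in the flask from Cp2TiCl2 and Mn; Nugent–RajanBabu reagent) reduces the conjugated aldehyde to a titanium-bound ketyl radical and turns 7 into the prenyl radical, and radical–radical coupling (Barbier-type α-prenylation) joins the carbonyl carbon to the unhindered CH2 end of the prenyl radical; this gives the linear C8–C9 bond that polar prenyl-metal additions do not give, C8 is formed racemic, and the allylic acetate and other alkenes are inert.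

Step 4
Reactants: 9 (2E,6E)-8-hydroxy-3,7,11-trimethyldodeca-2,6,10-trien-1-yl acetate (racemic at C8)
Product: 10 (2E,6E,8R)-8-hydroxy-3,7,11-trimethyldodeca-2,6,10-trien-1-yl acetate
Conditions: Ti(OiPr)4 (0.2 equiv), L-(+)-diisopropyl tartrate (0.3 equiv), t-BuOOH (0.6 equiv), 4 Å MS, CH2Cl2, −20 °C, to ca. 55% conversion
Reagents that add atoms: none
Why: Sharpless kinetic resolution: with L-(+)-DIPT the 8S enantiomer is epoxidised at its allylic C6–C7 alkene much faster, so the 8R alcohol is recovered in high ee (at most about 45% yield); the undirected alkenes stay intact.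

Step 5
Reactants: 11 methyl acetoacetate; 12 (E)-crotonaldehyde
Product: 14 methyl 6-methyl-2-oxocyclohex-3-ene-1-carboxylate (racemic), via ketol 13 (not isolated)
Conditions: NaOMe (0.1 equiv), MeOH, 0 °C to rt; then p-TsOH (cat.), toluene, reflux (Dean–Stark)
Reagents that add atoms: none
Why: Michael addition of the keto ester to the enal, intramolecular aldol and dehydration (Robinson-type annulation) place the methyl group next to the ester-bearing carbon, which fixes the later 1,2,3-substitution of the arene.

Step 6
Reactants: 14 methyl 6-methyl-2-oxocyclohex-3-ene-1-carboxylate (racemic)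
Product: 16 methyl 2-hydroxy-6-methylbenzoate, via bromoketone 15 (not isolated)
Conditions: Br2 (1.0 equiv), CHCl3, 0 °C; then reflux
Reagents that add atoms: none
Why: Bromination at the doubly activated carbon followed by loss of HBr and tautomerisation aromatises the ring to the salicylate (bromination–dehydrobromination).

Step 7
Reactants: 16 methyl 2-hydroxy-6-methylbenzoate; 17 methyl bromoacetate
Product: 19 methyl 3-hydroxy-4-methyl-1-benzofuran-2-carboxylate, via diester 18 (not isolated)
Conditions: K2CO3, DMF, 60 °C; then t-BuOK, THF, 0 °C to rt; 1 M HCl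
Reagents that add atoms: none
Why: Williamson O-alkylation, then Dieckmann condensation of the aryloxyacetate onto the aryl ester closes the furanone ring, driven by formation of the aromatic 3-hydroxybenzofuran enolate.

Step 8
Reactants: 19 methyl 3-hydroxy-4-methyl-1-benzofuran-2-carboxylate; 10 (2E,6E,8R)-8-hydroxy-3,7,11-trimethyldodeca-2,6,10-trien-1-yl acetate
Product: 20 methyl 2-[(2E,6E,8R)-8-hydroxy-3,7,11-trimethyldodeca-2,6,10-trien-1-yl]-4-methyl-3-oxo-2,3-dihydro-1-benzofuran-2-carboxylate (both C2 epimers)
Conditions: Pd(PPh3)4 (5 mol%), K2CO3 (1.5 equiv), DMF, rt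
Reagents that add atoms: none
Why: Tsuji–Trost allylation: zerovalent palladium ionises only the primary allylic acetate, the soft β-keto ester enolate attacks the unsubstituted allyl terminus (linear, 2E retained), O-allylation is reversible, and the ester blocks a second allylation; the new C2 centre is a mixture that is erased in step 9.

Step 9
Reactants: 20 methyl 2-[(2E,6E,8R)-8-hydroxy-3,7,11-trimethyldodeca-2,6,10-trien-1-yl]-4-methyl-3-oxo-2,3-dihydro-1-benzofuran-2-carboxylate (both C2 epimers)
Product: 21 2-[(2E,6E,8R)-8-hydroxy-3,7,11-trimethyldodeca-2,6,10-trien-1-yl]-4-methyl-1-benzofuran-3(2H)-one (both C2 epimers)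
Conditions: LiCl (3 equiv), H2O (2 equiv), DMSO, 130 °C, argon (strictly air-free)
Reagents that add atoms: none
Why: Krapcho dealkoxycarbonylation: chloride demethylates the non-enolisable β-keto ester and the carboxylate loses CO2; the C8 carbinol and the alkenes are untouched, and air is excluded because the product enolate autoxidises.

Step 10
Reactants: 21 2-[(2E,6E,8R)-8-hydroxy-3,7,11-trimethyldodeca-2,6,10-trien-1-yl]-4-methyl-1-benzofuran-3(2H)-one (both C2 epimers)
Product: 22 (2R)-2-hydroxy-2-[(2E,6E,8R)-8-hydroxy-3,7,11-trimethyldodeca-2,6,10-trien-1-yl]-4-methyl-1-benzofuran-3(2H)-one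
Conditions: O2 (1 atm), N-(9-anthracenylmethyl)cinchoninium or -cinchonidinium chloride (10 mol%, the pseudo-enantiomer that delivers 2R), P(OEt)3 (1.5 equiv), Cs2CO3 (0.3 equiv), toluene, −20 °C; AcOH quench at −20 °C, neutral work-up
Reagents that add atoms: dioxygen O=O
Why: Phase-transfer-catalysed aerobic α-hydroxylation: the aromatic benzofuran-3-olate passes an electron to triplet O2 and the radical pair collapses to the C2 hydroperoxide inside the chiral ammonium ion pair, which shields one face and sets 2R; P(OEt)3 reduces the hydroperoxide at once, and the isolated alkenes do not react with triplet oxygen.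

**Compound list**
1 | hex-1-en-5-yne | C=CCCC#C | starting material
2 | dimethyl[(1E)-2-methylhexa-1,5-dien-1-yl]alane | C=CCC/C(C)=C/[Al](C)C | intermediate
3 | (2E)-3-methylhepta-2,6-dien-1-ol, held as its aluminate alkoxide (drawn as the alcohol) | C=CCC/C(C)=C/CO | intermediate
4 | (2E)-3-methylhepta-2,6-dien-1-yl acetate | C=CCC/C(C)=C/COC(C)=O | intermediate
5 | methacrolein (2-methylprop-2-enal) | CC(=C)C=O | starting material
6 | (2E,6E)-3,7-dimethyl-8-oxoocta-2,6-dien-1-yl acetate | O=C/C(C)=C/CC/C(C)=C/COC(C)=O | intermediate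
7 | prenyl bromide (1-bromo-3-methylbut-2-ene) | CC(C)=CCBr | starting material
8 | (2E,6E)-3,7,11-trimethyl-8-(trimethylsilyloxy)dodeca-2,6,10-trien-1-yl acetate, racemic | CC(C)=CCC(O[Si](C)(C)C)/C(C)=C/CC/C(C)=C/COC(C)=O | intermediate
9 | (2E,6E)-8-hydroxy-3,7,11-trimethyldodeca-2,6,10-trien-1-yl acetate, racemic at C8 | CC(C)=CCC(O)/C(C)=C/CC/C(C)=C/COC(C)=O | intermediate
10 | (2E,6E,8R)-8-hydroxy-3,7,11-trimethyldodeca-2,6,10-trien-1-yl acetate | CC(C)=CC[C@@H](O)/C(C)=C/CC/C(C)=C/COC(C)=O | intermediate
11 | methyl acetoacetate (methyl 3-oxobutanoate) | COC(=O)CC(C)=O | starting material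
12 | (E)-crotonaldehyde ((2E)-but-2-enal) | C/C=C/C=O | starting material
13 | methyl 4-hydroxy-6-methyl-2-oxocyclohexane-1-carboxylate, diastereomer mixture | COC(=O)C1C(C)CC(O)CC1=O | intermediate
14 | methyl 6-methyl-2-oxocyclohex-3-ene-1-carboxylate, racemic | COC(=O)C1C(C)CC=CC1=O | intermediate
15 | methyl 1-bromo-6-methyl-2-oxocyclohex-3-ene-1-carboxylate, racemic | COC(=O)C1(Br)C(C)CC=CC1=O | intermediate
16 | methyl 2-hydroxy-6-methylbenzoate | COC(=O)c1c(C)cccc1O | intermediate
17 | methyl bromoacetate | COC(=O)CBr | starting material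
18 | methyl 2-(2-methoxy-2-oxoethoxy)-6-methylbenzoate | COC(=O)COc1cccc(C)c1C(=O)OC | intermediate
19 | methyl 3-hydroxy-4-methyl-1-benzofuran-2-carboxylate | COC(=O)c1oc2cccc(C)c2c1O | intermediate
20 | methyl 2-[(2E,6E,8R)-8-hydroxy-3,7,11-trimethyldodeca-2,6,10-trien-1-yl]-4-methyl-3-oxo-2,3-dihydro-1-benzofuran-2-carboxylate, both C2 epimers | CC(C)=CC[C@@H](O)/C(C)=C/CC/C(C)=C/CC1(C(=O)OC)Oc2cccc(C)c2C1=O | intermediate
21 | 2-[(2E,6E,8R)-8-hydroxy-3,7,11-trimethyldodeca-2,6,10-trien-1-yl]-4-methyl-1-benzofuran-3(2H)-one, both C2 epimers | CC(C)=CC[C@@H](O)/C(C)=C/CC/C(C)=C/CC1Oc2cccc(C)c2C1=O | intermediate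
22 | (2R)-2-hydroxy-2-[(2E,6E,8R)-8-hydroxy-3,7,11-trimethyldodeca-2,6,10-trien-1-yl]-4-methyl-1-benzofuran-3(2H)-one | CC(C)=CC[C@@H](O)/C(C)=C/CC/C(C)=C/C[C@@]1(O)Oc2cccc(C)c2C1=O | target

**Step count**
Total: 10 steps. Longest linear sequence: 7 steps (steps 1–4, then 8–10, from hex-1-en-5-yne); the aromatic branch (steps 5–7) joins at step 8.

**Steps most likely to fail, each with a fallback**

Step 3 (radical α-prenylation). The risks are the branched γ-adduct, pinacol dimerisation of the enal and Wurtz coupling of 7. The fallback sets out from 6. Asymmetric allylboration with (+)-Ipc2B(allyl) (Et2O, −78 °C, ethanolamine work-up) adds allyl to the Re face of the aldehyde and gives (2E,6E,8R)-8-hydroxy-3,7-dimethylundeca-2,6,10-trien-1-yl acetate F1. Cross-metathesis of its vinyl group with 2-methylbut-2-ene (second-generation Grubbs catalyst RuCl2(H2IMes)(PCy3)(=CHPh), CH2Cl2, rt) then installs the isopropylidene end. The fallback comes back to the route at 10, so 9 and the resolution of step 4 are left out.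

Step 8 (C-allylation). The risks are O-allylation, partial E/Z leakage in the allyl-palladium intermediate, and degradation of 20 in the hot Krapcho step that follows. The fallback sets out from 19. LiOH in THF/H2O at 0 °C gives 3-hydroxy-4-methyl-1-benzofuran-2-carboxylic acid F2. Pd(PPh3)4-catalysed decarboxylative allylation of this acid with 10 (THF, 50 °C) forms the C2–C1' bond with loss of CO2. The fallback comes back at 21, leaving out 20 and step 9.

Step 10 (enantioselective hydroxylation). The risks are low ee and epimerisation or cleavage of the hemiketal while base is present. The fallback sets out from 21. Air, Et3N (cat.) and P(OEt)3 in CH2Cl2 at 0 °C give the hemiketal without stereocontrol as (2RS)-2-hydroxy-2-[(2E,6E,8R)-8-hydroxy-3,7,11-trimethyldodeca-2,6,10-trien-1-yl]-4-methyl-1-benzofuran-3(2H)-one F3. The two C2 diastereomers are separated by preparative HPLC on a chiral stationary phase, which comes back at 22. The 2S epimer is re-equilibrated through ring–chain tautomerism (trace Et3N) and recycled.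

Further compounds
F1 | step 3 | (2E,6E,8R)-8-hydroxy-3,7-dimethylundeca-2,6,10-trien-1-yl acetate | C=CC[C@@H](O)/C(C)=C/CC/C(C)=C/COC(C)=O
F2 | step 8 | 3-hydroxy-4-methyl-1-benzofuran-2-carboxylic acid | OC(=O)c1oc2cccc(C)c2c1O
F3 | step 10 | (2RS)-2-hydroxy-2-[(2E,6E,8R)-8-hydroxy-3,7,11-trimethyldodeca-2,6,10-trien-1-yl]-4-methyl-1-benzofuran-3(2H)-one | CC(C)=CC[C@@H](O)/C(C)=C/CC/C(C)=C/CC1(O)Oc2cccc(C)c2C1=O
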